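**Retrosynthetic overview**
- The pyran (ring C) is closed last: the C8 tertiary hydroxyl adds to a side-chain C13=C14 alkene by selenoetherification, and selenoxide elimination then gives the vinyl group.
- The C8–O bond and the C2 carboxyl both come from Baeyer–Villiger cleavage of a one-carbon ketone bridge (C2) in a bicyclo[3.2.1]octanone, followed by hydrolysis.
- Key step: ring B is closed by a 6-exo radical cyclization that forms the C5–C10 bond onto the β-carbon of a cyclopentenone. The ketone bridge holds C1 axial, so the CMe2CO2Me group goes equatorial and ends cis to CH2CO2H.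
- The cyclopentenone template is built from (S)-4-silyloxycyclopentenone by conjugate addition (C9), methyl cuprate addition/dehydrogenation (C20), then allylation and methylation (C8).
- Ring order: temporary cyclopentenone, then ring B (radical), bridge excised, then ring C.

Assumption: the SMILES is taken literally, so CH2CO2H and CMe2CO2H are cis on the cyclohexane (the ring H next to CMe2CO2H is cis to the adjacent ring methyl); commercial 3-methylpenta-1,3-diene (E/Z) is drawn as (E) because that alkene geometry is erased in step 10.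

Atom labels: C1 = CH2 of CH2CO2H, C2 = its CO2H, C3 = CO2H on CMe2, C4 = CMe2, C5 = ring CH bearing C4, C6 and C7 = ring CH2, C8 = ring C(CH3)–O, C9 = ring-fusion CH, C10 = ring C(CH3)(CH2CO2H), C11 and C12 = pyran CH2, C13 = pyran C(CH3)(vinyl), C14=C15 = vinyl, C16 = methyl on C13, C20 = methyl on C10.

**Step 1**
Reactants: 1 (E)-3-methylpenta-1,3-diene; 2 (S)-4-[(tert-butyldimethylsilyl)oxy]cyclopent-2-en-1-one
Product: 6 (4S)-4-[(E)-3-methylpent-3-en-1-yl]cyclopent-2-en-1-one, via alkylzirconocene chloride 3 (not isolated), via zirconium enolate 4 (not isolated), via silyloxy ketone 5 (not isolated)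
Conditions: Cp2Zr(H)Cl (1.05 equiv), THF, 40 °C; CuBr·SMe2 (10 mol %), 2, 40 °C; then MeOH, DBU, 25 °C
Reagents that add atoms: none
Why: Hydrozirconation puts zirconium on the terminal carbon of the diene, copper-catalysed conjugate addition of the alkylzirconocene enters the enone face anti to the silyloxy group and so sets C9, and DBU then expels silanolate by E1cB elimination to give the transposed enone.

**Step 2**
Reactants: 6 (4S)-4-[(E)-3-methylpent-3-en-1-yl]cyclopent-2-en-1-one
Product: 8 (4S)-3-methyl-4-[(E)-3-methylpent-3-en-1-yl]cyclopent-2-en-1-one, via lithium enolate 7 (not isolated)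
Conditions: Me2CuLi (from MeLi and CuI), Et2O/THF, −78 °C; then PhS(Cl)=N-t-Bu, −78 °C to 25 °C
Reagents that add atoms: lithium dimethylcuprate, [Li+].C[Cu-]C
Why: Conjugate addition of Me2CuLi brings in the C20 methyl and the enolate is dehydrogenated in the same flask by Mukaiyama's sulfinimidoyl chloride, so the enone returns with C10 fully substituted while C9 is untouched.

**Step 3**
Reactants: 8 (4S)-3-methyl-4-[(E)-3-methylpent-3-en-1-yl]cyclopent-2-en-1-one; 9 3-bromoprop-1-ene
Product: 11 (4S,5S)-3-methyl-4-[(E)-3-methylpent-3-en-1-yl]-5-(prop-2-en-1-yl)cyclopent-2-en-1-one, via lithium dienolate 10 (not isolated)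
Conditions: LiN(i-Pr)2 (LDA), THF, −78 °C; then 9, −78 °C to −30 °C
Reagents that add atoms: none
Why: Kinetic α′-deprotonation gives the cross-conjugated dienolate and SN2 allylation at C8 occurs anti to the C9 side chain (this centre is set again in step 4).

**Step 4**
Reactants: 11 (4S,5S)-3-methyl-4-[(E)-3-methylpent-3-en-1-yl]-5-(prop-2-en-1-yl)cyclopent-2-en-1-one
Product: 13 (4R,5R)-3,5-dimethyl-4-[(E)-3-methylpent-3-en-1-yl]-5-(prop-2-en-1-yl)cyclopent-2-en-1-one, via lithium enolate 12 (not isolated)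
Conditions: LiN(i-Pr)2 (LDA), THF/DMPU, −78 °C; then MeI, −78 °C to −20 °C
Reagents that add atoms: iodomethane, CI
Why: The second α′-enolate alkylation creates the quaternary C8, with MeI attacking the enolate face anti to the neighbouring C9 side chain, which leaves the allyl group cis to that chain as the later bridge requires.

**Step 5**
Reactants: 13 (4R,5R)-3,5-dimethyl-4-[(E)-3-methylpent-3-en-1-yl]-5-(prop-2-en-1-yl)cyclopent-2-en-1-one
Product: 14 3-[(1R,5R)-1,4-dimethyl-5-[(E)-3-methylpent-3-en-1-yl]-2-oxocyclopent-3-en-1-yl]propanal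
Conditions: PdCl2(PhCN)2 (12 mol %), CuCl2·2H2O (12 mol %), AgNO2 (6 mol %), O2 (1 atm), t-BuOH/MeNO2 15:1, 25 °C
Reagents that add atoms: dioxygen, O=O
Why: Nitrite-modified aldehyde-selective Wacker oxidation converts only the monosubstituted terminal alkene, anti-Markovnikov, into the C5 aldehyde, while the trisubstituted alkene and the enone do not react.

**Step 6**
Reactants: 14 3-[(1R,5R)-1,4-dimethyl-5-[(E)-3-methylpent-3-en-1-yl]-2-oxocyclopent-3-en-1-yl]propanal; 15 methyl 2-methylpropanoate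
Product: 18 methyl 5-[(1R,5R)-1,4-dimethyl-5-[(E)-3-methylpent-3-en-1-yl]-2-oxocyclopent-3-en-1-yl]-2,2-dimethyl-3-[(phenoxycarbonothioyl)oxy]pentanoate (both epimers at the oxygenated carbon), via lithium ester enolate 16 (not isolated), via lithium aldolate 17 (not isolated)
Conditions: LiN(i-Pr)2 (LDA), 15, THF, −78 °C; then 14, −78 °C; then PhOC(S)Cl, −78 °C to 0 °C
Reagents that add atoms: O-phenyl carbonochloridothioate, S=C(Cl)Oc1ccccc1
Why: Aldol addition of the ester enolate to the aldehyde forms the C4–C5 bond with C4 already quaternary, and O-acylation of the aldolate gives the Barton–McCombie radical precursor; the C5 configuration is irrelevant because C5 becomes a radical.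

**Step 7 (key step)**
Reactants: 18 methyl 5-[(1R,5R)-1,4-dimethyl-5-[(E)-3-methylpent-3-en-1-yl]-2-oxocyclopent-3-en-1-yl]-2,2-dimethyl-3-[(phenoxycarbonothioyl)oxy]pentanoate
Product: 19 methyl 2-[(1R,2S,5R,8R)-1,5-dimethyl-8-[(E)-3-methylpent-3-en-1-yl]-6-oxobicyclo[3.2.1]octan-2-yl]-2-methylpropanoate
Conditions: (Me3Si)3SiH (1.5 equiv, syringe pump, 8 h), AIBN (0.3 equiv), toluene (5 mM), 90 °C
Reagents that add atoms: none
Why: Barton–McCombie fragmentation releases the secondary C5 radical, which closes ring B by 6-exo-trig Giese addition to the enone β-carbon C10 before hydrogen transfer to the α-keto radical; C10 is fixed by the bicyclo[3.2.1] bridge that keeps C1 on the ketone side, and in the chair transition state CMe2CO2Me sits equatorial because the axial site is blocked by the syn C9 side chain, which places C4 cis to C1.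

**Step 8**
Reactants: 19 methyl 2-[(1R,2S,5R,8R)-1,5-dimethyl-8-[(E)-3-methylpent-3-en-1-yl]-6-oxobicyclo[3.2.1]octan-2-yl]-2-methylpropanoate
Product: 20 methyl 2-[(1R,5S,6S,9R)-1,5-dimethyl-9-[(E)-3-methylpent-3-en-1-yl]-3-oxo-2-oxabicyclo[3.3.1]nonan-6-yl]-2-methylpropanoate
Conditions: Me3SiOOSiMe3 (2 equiv), Me3SiOTf (10 mol %), CH2Cl2, −40 °C to −20 °C
Reagents that add atoms: bis(trimethylsilyl) peroxide, C[Si](C)(C)OO[Si](C)(C)C
Why: Baeyer–Villiger oxidation with migration of the quaternary bridgehead C8 (with retention) installs the C8–O bond, and the silyl peroxide/Me3SiOTf system does not epoxidise the isolated trisubstituted alkene.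

**Step 9**
Reactants: 20 methyl 2-[(1R,5S,6S,9R)-1,5-dimethyl-9-[(E)-3-methylpent-3-en-1-yl]-3-oxo-2-oxabicyclo[3.3.1]nonan-6-yl]-2-methylpropanoate
Product: 22 2-[(1S,2S,3R,4R)-2-(carboxymethyl)-4-hydroxy-2,4-dimethyl-3-[(E)-3-methylpent-3-en-1-yl]cyclohexyl]-2-methylpropanoic acid, via dipotassium salt 21 (not isolated)
Conditions: KOH (10 equiv), EtOH/H2O 4:1, 80 °C; then 1 M HCl to pH 4, 0 °C
Reagents that add atoms: potassium hydroxide, [K+].[OH-]
Why: Saponification opens the bridged δ-lactone and cleaves the hindered methyl ester, freeing the tertiary C8 hydroxyl and both acids without touching any stereocentre.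

**Step 10**
Reactants: 22 2-[(1S,2S,3R,4R)-2-(carboxymethyl)-4-hydroxy-2,4-dimethyl-3-[(E)-3-methylpent-3-en-1-yl]cyclohexyl]-2-methylpropanoic acid
Product: 25 2-[(2R,4aR,5S,6S,8aR)-5-(carboxymethyl)-2-ethenyl-2,5,8a-trimethyloctahydro-2H-chromen-6-yl]-2-methylpropanoic acid, via selenide 23 (not isolated), via selenoxide 24 (not isolated)
Conditions: N-(phenylseleno)phthalimide, CH2Cl2, 0 °C; then 30% H2O2, pyridine, 0 °C to 25 °C
Reagents that add atoms: none
Why: In this phenylselenoetherification the C8 hydroxyl attacks the seleniranium ion at the more substituted carbon C13 (6-exo, anti addition) through a chair with the small C16 methyl axial (cis to the C8 methyl) and the bulky selenium-bearing carbon equatorial, which sets C13, and selenoxide syn-elimination can only go toward C15 and so gives the vinyl group; the trans ring fusion follows from the C8 and C9 centres already in place.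

**Compound list**
1 | (E)-3-methylpenta-1,3-diene | C/C=C(\C)C=C | starting material
2 | (S)-4-[(tert-butyldimethylsilyl)oxy]cyclopent-2-en-1-one | O=C1C=C[C@@H](O[Si](C)(C)C(C)(C)C)C1 | starting material
3 | chlorobis(cyclopentadienyl)[(E)-3-methylpent-3-en-1-yl]zirconium | C/C=C(\C)CC[Zr](Cl)(C1C=CC=C1)C1C=CC=C1 | intermediate
4 | chlorobis(cyclopentadienyl)zirconium (3S,4S)-4-[(tert-butyldimethylsilyl)oxy]-3-[(E)-3-methylpent-3-en-1-yl]cyclopent-1-en-1-olate | C/C=C(\C)CC[C@H]1C=C(O[Zr](Cl)(C2C=CC=C2)C2C=CC=C2)C[C@@H]1O[Si](C)(C)C(C)(C)C | intermediate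
5 | (3S,4S)-4-[(tert-butyldimethylsilyl)oxy]-3-[(E)-3-methylpent-3-en-1-yl]cyclopentan-1-one | C/C=C(\C)CC[C@H]1CC(=O)C[C@@H]1O[Si](C)(C)C(C)(C)C | intermediate
6 | (4S)-4-[(E)-3-methylpent-3-en-1-yl]cyclopent-2-en-1-one | C/C=C(\C)CC[C@H]1CC(=O)C=C1 | intermediate
7 | lithium (3R,4S)-3-methyl-4-[(E)-3-methylpent-3-en-1-yl]cyclopent-1-en-1-olate | C/C=C(\C)CC[C@H]1CC([O-])=C[C@@H]1C.[Li+] | intermediate
8 | (4S)-3-methyl-4-[(E)-3-methylpent-3-en-1-yl]cyclopent-2-en-1-one | C/C=C(\C)CC[C@H]1CC(=O)C=C1C | intermediate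
9 | 3-bromoprop-1-ene (allyl bromide) | C=CCBr | starting material
10 | lithium (3S)-4-methyl-3-[(E)-3-methylpent-3-en-1-yl]cyclopenta-1,4-dien-1-olate | C/C=C(\C)CC[C@H]1C=C([O-])C=C1C.[Li+] | intermediate
11 | (4S,5S)-3-methyl-4-[(E)-3-methylpent-3-en-1-yl]-5-(prop-2-en-1-yl)cyclopent-2-en-1-one | C/C=C(\C)CC[C@H]1[C@H](CC=C)C(=O)C=C1C | intermediate
12 | lithium (3R)-4-methyl-3-[(E)-3-methylpent-3-en-1-yl]-2-(prop-2-en-1-yl)cyclopenta-1,4-dien-1-olate | C/C=C(\C)CC[C@H]1C(CC=C)=C([O-])C=C1C.[Li+] | intermediate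
13 | (4R,5R)-3,5-dimethyl-4-[(E)-3-methylpent-3-en-1-yl]-5-(prop-2-en-1-yl)cyclopent-2-en-1-one | C/C=C(\C)CC[C@H]1[C@](CC=C)(C)C(=O)C=C1C | intermediate
14 | 3-[(1R,5R)-1,4-dimethyl-5-[(E)-3-methylpent-3-en-1-yl]-2-oxocyclopent-3-en-1-yl]propanal | C/C=C(\C)CC[C@H]1[C@](CCC=O)(C)C(=O)C=C1C | intermediate
15 | methyl 2-methylpropanoate | COC(=O)C(C)C | starting material
16 | lithium 1-methoxy-2-methylprop-1-en-1-olate | COC([O-])=C(C)C.[Li+] | intermediate
17 | lithium 1-[(1R,5R)-1,4-dimethyl-5-[(E)-3-methylpent-3-en-1-yl]-2-oxocyclopent-3-en-1-yl]-5-methoxy-4,4-dimethyl-5-oxopentan-3-olate (both epimers at the carbinol carbon) | C/C=C(\C)CC[C@H]1[C@](CCC([O-])C(C)(C)C(=O)OC)(C)C(=O)C=C1C.[Li+] | intermediate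
18 | methyl 5-[(1R,5R)-1,4-dimethyl-5-[(E)-3-methylpent-3-en-1-yl]-2-oxocyclopent-3-en-1-yl]-2,2-dimethyl-3-[(phenoxycarbonothioyl)oxy]pentanoate (both epimers at the oxygenated carbon) | C/C=C(\C)CC[C@H]1[C@](CCC(OC(=S)Oc2ccccc2)C(C)(C)C(=O)OC)(C)C(=O)C=C1C | intermediate
19 | methyl 2-[(1R,2S,5R,8R)-1,5-dimethyl-8-[(E)-3-methylpent-3-en-1-yl]-6-oxobicyclo[3.2.1]octan-2-yl]-2-methylpropanoate | C/C=C(\C)CC[C@H]1[C@@]2(C)CC[C@H](C(C)(C)C(=O)OC)[C@]1(C)CC2=O | intermediate
20 | methyl 2-[(1R,5S,6S,9R)-1,5-dimethyl-9-[(E)-3-methylpent-3-en-1-yl]-3-oxo-2-oxabicyclo[3.3.1]nonan-6-yl]-2-methylpropanoate | C/C=C(\C)CC[C@H]1[C@@]2(C)CC[C@H](C(C)(C)C(=O)OC)[C@]1(C)CC(=O)O2 | intermediate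
21 | dipotassium 2-[(1S,2S,3R,4R)-2-(carboxylatomethyl)-4-hydroxy-2,4-dimethyl-3-[(E)-3-methylpent-3-en-1-yl]cyclohexyl]-2-methylpropanoate | C/C=C(\C)CC[C@H]1[C@@](O)(C)CC[C@H](C(C)(C)C(=O)[O-])[C@]1(C)CC(=O)[O-].[K+].[K+] | intermediate
22 | 2-[(1S,2S,3R,4R)-2-(carboxymethyl)-4-hydroxy-2,4-dimethyl-3-[(E)-3-methylpent-3-en-1-yl]cyclohexyl]-2-methylpropanoic acid | C/C=C(\C)CC[C@H]1[C@@](O)(C)CC[C@H](C(C)(C)C(=O)O)[C@]1(C)CC(=O)O | intermediate
23 | 2-[(2R,4aR,5S,6S,8aR)-5-(carboxymethyl)-2,5,8a-trimethyl-2-[1-(phenylselanyl)ethyl]octahydro-2H-chromen-6-yl]-2-methylpropanoic acid (selenium-bearing carbon: single epimer from anti addition, not specified, lost in the elimination) | CC([Se]c1ccccc1)[C@@]1(C)CC[C@@H]2[C@@](C)(CC(=O)O)[C@@H](C(C)(C)C(=O)O)CC[C@@]2(C)O1 | intermediate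
24 | selenoxide of 23 | CC([Se](=O)c1ccccc1)[C@@]1(C)CC[C@@H]2[C@@](C)(CC(=O)O)[C@@H](C(C)(C)C(=O)O)CC[C@@]2(C)O1 | intermediate
25 | 2-[(2R,4aR,5S,6S,8aR)-5-(carboxymethyl)-2-ethenyl-2,5,8a-trimethyloctahydro-2H-chromen-6-yl]-2-methylpropanoic acid | C=C[C@@]1(C)CC[C@@H]2[C@@](C)(CC(=O)O)[C@@H](C(C)(C)C(=O)O)CC[C@@]2(C)O1 | target

**Total step count:** 10. **Longest linear sequence:** 10 steps (from 2).

**Steps most likely to fail, with fallbacks**

Step 7 (key radical cyclization). The C5 radical is neopentyl-like and must attack a β,β-disubstituted enone carbon, so premature reduction can win. The fallback reverses the roles of the two carbons and sets out from 14. Wittig olefination with Ph3P=C(CH3)CO2CH3 (toluene, 80 °C) gives the enone enoate F1. SmI2 (2.5 equiv) with HMPA and t-BuOH in THF at −78 °C reduces the enone to its radical anion, whose β-carbon C10 adds 6-exo to the enoate β-carbon C5 in the same bridged chair, giving the monomethyl keto ester F2. Treatment of F2 with LiN(i-Pr)2 (2.2 equiv, THF/HMPA) forms the ketone enolate and then the ester enolate; MeI (1.0 equiv) alkylates the more basic ester enolate at C4, and protonation returns the route at 19.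

Step 8 (Baeyer–Villiger beside a trisubstituted alkene). If the silyl peroxide system attacks the alkene or is too sluggish, the fallback sets out from 19 and uses mCPBA (2.5 equiv, NaHCO3, CH2Cl2). Both the ring expansion and the epoxidation are accepted, giving the epoxy lactone F3. The alkene is then restored by oxygen-atom transfer to PPh3 with CH3ReO3 (5 mol %) in benzene at 60 °C, coming back at 20; the alkene geometry does not matter.

Step 10 (pyran closure and C13). Closing ring C forces ring B into the chair with axial CMe2CO2H and 1,3-diaxial methyl groups, and the C13 selectivity rests on a steric argument. The fallback sets out from 20 and builds C13 by nucleophilic vinylation instead. Ozonolysis (O3, CH2Cl2/MeOH, −78 °C; Me2S) gives the keto lactone F4. HCl in MeOH with HC(OMe)3 at 25 °C opens the lactone to the methyl ester and ties the C8 hydroxyl and the C13 ketone into the cyclic methyl ketal diester F5. BF3·OEt2 with potassium vinyltrifluoroborate (CH2Cl2/MeCN, −20 °C) ionises the ketal, and the vinyl group adds to the oxocarbenium ion from the face anti to the axial C8 methyl, giving the vinyl pyran diester F6. KOH in EtOH/H2O at 80 °C then delivers 25.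

**Further compounds**
F1 | step 7 | methyl (E)-5-[(1R,5R)-1,4-dimethyl-5-[(E)-3-methylpent-3-en-1-yl]-2-oxocyclopent-3-en-1-yl]-2-methylpent-2-enoate | C/C=C(\C)CC[C@H]1[C@](CC/C=C(\C)C(=O)OC)(C)C(=O)C=C1C
F2 | step 7 | methyl 2-[(1S,2R,5R,8R)-1,5-dimethyl-8-[(E)-3-methylpent-3-en-1-yl]-6-oxobicyclo[3.2.1]octan-2-yl]propanoate (both epimers at the ester α-carbon) | C/C=C(\C)CC[C@H]1[C@@]2(C)CC[C@H](C(C)C(=O)OC)[C@]1(C)CC2=O
F3 | step 8 | methyl 2-[(1R,5S,6S,9R)-9-[2-(2,3-dimethyloxiran-2-yl)ethyl]-1,5-dimethyl-3-oxo-2-oxabicyclo[3.3.1]nonan-6-yl]-2-methylpropanoate (epoxide epimers) | CC1OC1(C)CC[C@H]1[C@@]2(C)CC[C@H](C(C)(C)C(=O)OC)[C@]1(C)CC(=O)O2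
F4 | step 10 | methyl 2-[(1R,5S,6S,9R)-1,5-dimethyl-3-oxo-9-(3-oxobutyl)-2-oxabicyclo[3.3.1]nonan-6-yl]-2-methylpropanoate | CC(=O)CC[C@H]1[C@@]2(C)CC[C@H](C(C)(C)C(=O)OC)[C@]1(C)CC(=O)O2
F5 | step 10 | methyl 2-[(4aR,5S,6S,8aR)-2-methoxy-5-(2-methoxy-2-oxoethyl)-2,5,8a-trimethyloctahydro-2H-chromen-6-yl]-2-methylpropanoate (both ketal epimers) | COC1(C)CC[C@@H]2[C@@](C)(CC(=O)OC)[C@@H](C(C)(C)C(=O)OC)CC[C@@]2(C)O1
F6 | step 10 | methyl 2-[(2R,4aR,5S,6S,8aR)-2-ethenyl-5-(2-methoxy-2-oxoethyl)-2,5,8a-trimethyloctahydro-2H-chromen-6-yl]-2-methylpropanoate | C=C[C@@]1(C)CC[C@@H]2[C@@](C)(CC(=O)OC)[C@@H](C(C)(C)C(=O)OC)CC[C@@]2(C)O1
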